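(Its constants are those of an exercise; the run is a simulation.)

Time separates these two flasks: larch runs 40 s, alder 10 s, on the same charges.

| setting | larch | alder |
|---|---|---|
| free monomer | 1.5 M (fed, over 1.5 s) | 1.5 M (fed, over 1.5 s) |
| protic impurity | 0.0300 M | 0.0300 M |
| initiator | 2.5 mol% | 2.5 mol% |
| time | 40 s | 10 s |
| remark | the fed solution adds 0.10 times the starting volume | the fed solution adds 0.10 times the starting volume |

    free monomer + initiator → living end + monomer in chains (k1 = 2.03 L mol⁻¹ s⁻¹)
    free monomer + living end → monomer in chains + living end, rate k2*[living end]*[free monomer] (k2 = 1.62 L mol⁻¹ s⁻¹)
    protic impurity + free monomer → quenched substrate (k3 = 42.0 L mol⁻¹ s⁻¹)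
    2 initiator → spent initiator (k4 = 0.421 L mol⁻¹ s⁻¹)
    monomer in chains → over-reaction product (k5 = 2.55 × 10⁻⁵ s⁻¹)

- two of one species on the left: rate k times its square, two consumed each time
- amounts are per litre of the starting volume; all of the dose is in the solution fed
- the average divides the monomer in chains by the number of chains begun, living and dead together
- run time (larch): 40 s

1. which of the two ends with the longer chains by the average number of monomer units in a chain (chains begun, living or dead) ("neither" if they lie within 10 %) (larch / alder / neither)
2. average number of monomer units in a chain (chains begun, living or dead) at the end, larch
3. average number of monomer units in a chain (chains begun, living or dead) at the end, alder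

The concentration to watch is the living end. Growth goes at its constant times living end times free monomer. While the living end stands still, free monomer therefore falls first order (pseudo-first-order). My bench rule is one initiator, one living end, diluted by the feed. That gives 0.0341 M and a decay constant of 0.0552 s⁻¹. So 12.6 s is the monomer half-life: ln(2) over the growth constant times the living end.

Two corrections come first. With concentrations held at their charge, protic impurity halves free monomer in 0.55 s, far faster than the growth does. So I take 0.0300 M off the charge, leaving 1.47 M. Initiator reacts with itself far more slowly than with monomer, so I count chains begun as its charge, 0.0375 M. I start the clock at mid-feed and divide the monomer gone into chains by the chains begun. Larch comes to 34.7 and alder to 15.7, so I commit to larch.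

The rule needs the ends in place before much monomer has gone. At the diluted monomer charge, initiator halves in 0.250 s, much shorter than the monomer half-life. But the feed lasts 1.5 s. With monomer rising steadily from nothing, I reckon about 0.826 s for that halving, still much shorter than the monomer half-life. The border of the rule is the ratio of this formation time to the monomer half-life, here 0.0656: at one, ends take as long to form as monomer takes to halve.

The forecast says 35.3 for larch and 15.9 for alder, with larch longer, a little above mine. Its ground is “After that, M decays first-order”.

The flask gives 35.2 for larch and 15.9 for alder, and larch has the longer chains. At 5.03 s in alder, free monomer has a half-life of 13 s by growth, with the living end at 0.0334 M. Alder stops inside one such half-life with 59.1 % of its free monomer standing, while larch runs 3.12 half-lives and ends at 11.6 %. For the neighbour of alder charged with 10 mol% initiator, the monomer half-life reckons to 3.14 s. That flask holds 0.126 M of living end and ends with 14.5 % free monomer, at an average length of 9.03.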